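## Structural features

The target is a flavonol. Benzene ring A is fused through C4a–C8a to 4-pyranone ring C, which carries a 4-hydroxy-3-methoxyphenyl ring B at C2 and an enolic hydroxyl at C3. Ring A is substituted everywhere except C6: the ring oxygen O1 on C8a, a methoxy group on C8, a prenyl (3-methylbut-2-enyl) ether on C7 and a hydroxyl on C5 that is chelated to the C4 carbonyl. There is no stereocentre, and the prenyl double bond carries two identical methyl groups, so no configuration has to be set or preserved. The fragile parts are the allylic aryl ether at C7, the 3-hydroxypyranone enol and the electron-rich ring A. The ether is ionised by protic and Lewis acids, is open to π-allyl formation with zerovalent palladium, and its alkene is easily hydrogenated, epoxidised and halogenated; the enol is oxidised in air under strongly basic conditions. The real difficulty is regiochemical. Ring A is 1,2,3,5-tetraoxygenated and the two oxygens flanking the C8 methoxy group (O7 and O1) must end up different. In addition, three hydroxyls (C3, C5, C4') must be unmasked by a method that spares the prenyl ether, which excludes acid-cleaved acetals, hydrogenolysis and Lewis-acidic dealkylation. The key step uses the fact that C4 lies between C4a and C3 while O1 sits on C8a, ortho to C4a. An ortho-iodophenol (I on C4a, OH on C8a), carbon monoxide (C4) and the ring B arylacetylene (C3 and C2) therefore hold every atom of ring C.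

## Logic of the disconnections

**20 ⇒ 19.** The O5–Si and O4'–Si bonds are cut last. Both phenols have to stay masked through the amide-base step, and silicon lets them be freed by buffered fluoride. This changes nothing in the skeleton but decouples the unmasking from the prenyl ether. The forward step must therefore work without acid, reductant or oxidant.

**19 ⇒ 16.** The C3–O bond is cut. C3–H is the most acidic C–H of a flavone (vinylic and next to the C4 carbonyl), so the oxygen can be added after ring C exists. The gain is a plain flavone, which is what the three-component closure delivers. The forward step must metalate only C3 and use an oxidant that leaves the isolated alkene alone.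

**16 ⇒ 9 + 12 + 13.** C4a–C4, C4–C3 and O1–C2 are cut together, which removes ring C in one operation. Ring A and ring B become two arenes of similar size, neither needing a preformed carbonyl carbon, because 13 supplies C4. The forward step must insert 13 before alkynyl transfer, close 6-endo and close only through O1. For that reason 9 carries a free hydroxyl on C8a and a silyl ether on O5.

**9 ⇒ 7 + 8.** The O7–CH2 bond is cut. This lets the iodine be introduced before the alkene is present, on a precursor in which it has no regiochemical choice. The gain is a symmetric-origin iodo-diol plus commercial 8. The forward alkylation must tell O7 (para to iodine) from O8a (ortho to iodine).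

**7 ⇒ 6.** The C4a–I bond is cut. In 6 the two open ring positions are related by the mirror plane through C2 and C5, so mono-iodination can give only one constitution. The forward step only has to stop after one substitution.

**6 ⇒ 5 ⇒ 4.** The two phenols of 6 are re-masked as acetates, and then the O5–Si bond is cut. In 4 the C5 hydroxyl is the only free one, so silylation is unambiguous. Acetate and silyl ether are orthogonal, so the forward deacylation must not touch silicon.

**4 ⇒ 2 (through 3).** The C5–O bond is cut. C5 is meta to both acyloxy groups, so electrophilic substitution cannot reach it. It is, however, the only C–H without an ortho neighbour, which suits sterically controlled iridium-catalysed borylation followed by oxidation. The gain is a simple 1,2,3-trioxygenated benzene. The oxidation must tolerate aryl esters.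

**2 ⇒ 1.** The two acyl C–O bonds are cut, leading to commercial 1. The acetates keep the ring symmetric and keep free O–H groups away from the boron reagent.

**12 ⇒ 11 ⇒ 10.** The alkyne carbon that becomes C3 is removed (one-carbon homologation of an aldehyde), then the O4'–Si bond is cut. This leads to commercial 10. The homologation must avoid alkoxide bases, which would cleave the para-formyl aryl silyl ether.

## Other disconnections considered

**Alternative 1:** The cut runs through ring A itself (C8–C8a and C4a–C5).
- **Forward step.** The diene 4-(benzyloxy)-2-(tert-butyldimethylsilyloxy)furan A1 would add to methyl 3-bromopropiolate A2. The oxygen-bridged adduct would open and aromatise to methyl 4-(benzyloxy)-2-bromo-6-(tert-butyldimethylsilyloxy)-3-hydroxybenzoate A3. In A3 the ester carbon is the future C4, bromine marks C8a, the free hydroxyl is O8, and the silyl and benzyl ethers are O5 and O7.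
- **In favour.** Every ring A position leaves the cycloaddition differentiated, with regiochemistry fixed by the polarisation of diene and dienophile. On this point it is better than the chosen plan, which must tell O7 from O8a by a selective alkylation. C4 is also already bonded to C4a.
- **Against.** All of ring C remains to be built: C8a–Br to C8a–O, a Claisen-type union with a ring B ketone, cyclodehydration, then C3 oxygenation. The O7 benzyl ether must be exchanged for prenyl before any hydrogenolysis becomes impossible. A1 is a hydrolytically sensitive silyl ketene acetal and A2 an unstable, lachrymatory alkyne.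
- **Comparison.** Structurally the two plans are equal (no stereocentre in either). Mechanistically, a concerted cycloaddition plus fragmentation replaces a catalytic cascade. In step economy the chosen plan is clearly shorter, since it closes ring C from three components in one step.

**Alternative 2:** The cut is the C2=C3 double bond.
- **Forward step.** A ring A aryl ester of the ring B acid bearing an ortho (alkoxy)acyl ylide would be heated: 6-methoxy-3-(methoxymethoxy)-5-(prenyloxy)-2-{2-[2-(trimethylsilyl)ethoxy]-2-(triphenylphosphoranylidene)acetyl}phenyl 3-methoxy-4-(methoxymethoxy)benzoate A4. The ylide carbon (C3) would attack the ester carbonyl (C2) and phosphorus would leave as its oxide. The product is 5,4'-bis(methoxymethoxy)-8,3'-dimethoxy-7-(prenyloxy)-3-[2-(trimethylsilyl)ethoxy]flavone A5.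
- **In favour.** The 3-oxygen is in place when the ring closes, so no C3 carbanion is needed afterwards, and no transition metal meets the prenyl ether. On both points it is better than the chosen plan.
- **Against.** Ester carbonyls are poor Wittig acceptors, and prolonged heating brings the aryl prenyl ether towards Claisen rearrangement. A4 needs the same differentiated ring A phenol plus a C-acylation, α-functionalisation and phosphonium salt formation, so the ring A problem is not eased (equal at best). The acetal groups of A5 need acid for removal, which the prenyl ether is not expected to tolerate.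
- **Comparison.** Convergence is equal (late esterification against late coupling). The linear sequence to A4 is longer, and one step is saved after ring closure.

**Alternative 3:** The cut is C4–C4a.
- **Forward step.** (E)-2-(Benzyloxy)-3-[3,5-bis(benzyloxy)-2-methoxyphenoxy]-3-[4-(benzyloxy)-3-methoxyphenyl]acrylic acid A6 would be activated as a mixed anhydride or in a strongly acidic dehydrating medium. Its acyl cation would attack C4a to give 3,5,7,4'-tetrakis(benzyloxy)-8,3'-dimethoxyflavone A7.
- **In favour.** Only one ortho position of the aryloxy ring is free (C8 is blocked), so the regiochemistry is as secure as in the chosen plan (equal). O3 is present from the start (better). No metal or pressurised gas is needed (better in operation).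
- **Against.** The acidic electrophilic conditions exclude a prenyl ether and threaten benzyl ethers. A7 would therefore give four free hydroxyls on debenzylation, and O7 would then have to be prenylated selectively beside the 4'- and 3-hydroxyls, which is not dependable. A6 also needs a defined double-bond geometry, since only the isomer with the acid cis to the aryloxy group can close.
- **Comparison.** Mechanistically this is a reliable electrophilic substitution on an electron-rich ring, against a neutral catalytic cascade. The step count to the core is similar, but the prenyl placement adds steps afterwards.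

Key step: step 9

Remark on the chemistry: the target has no stereogenic element. Both phenol protecting groups are triisopropylsilyl ethers, because an acetal such as methoxymethyl would need protic acid for removal, which the prenyl aryl ether is not expected to tolerate.

## Route

Step 1
Reactants: 1 2-methoxyresorcinol (2-methoxybenzene-1,3-diol)
Product: 2 2-methoxy-1,3-phenylene diacetate
Conditions: Ac2O, pyridine, DMAP (cat.), CH2Cl2, 0 °C → rt
Reagents that add atoms: acetic anhydride, CC(=O)OC(C)=O
Why: Exhaustive O-acylation of both phenols (nucleophilic acyl substitution); the acetates keep the ring symmetric, keep O–H groups away from the boron reagent, and can later be removed under neutral conditions beside an aryl silyl ether.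

Step 2
Reactants: 2 2-methoxy-1,3-phenylene diacetate
Product: 4 5-hydroxy-2-methoxy-1,3-phenylene diacetate, via aryl pinacol boronate 3 (not isolated)
Conditions: [Ir(OMe)(cod)]2 (1.5 mol %), dtbpy (3 mol %), B2pin2, THF, 80 °C; then KHSO5 (as 2KHSO5·KHSO4·K2SO4), acetone/H2O, rt
Reagents that add atoms: potassium peroxymonosulfate, [K+].[O-]S(=O)(=O)OO
Why: Sterically controlled iridium-catalysed aromatic C–H borylation takes the only C–H bond without an ortho substituent (C5, para to the methoxy group), and the boronate is oxidised in the same flask to the phenol at the same carbon (one-pot borylation–oxidation); aryl acetates tolerate both stages because the oxidant solution is slightly acidic.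

Step 3
Reactants: 4 5-hydroxy-2-methoxy-1,3-phenylene diacetate
Product: 5 2-methoxy-5-[(triisopropylsilyl)oxy]-1,3-phenylene diacetate
Conditions: TIPSOTf, 2,6-lutidine, CH2Cl2, −78 → 0 °C
Reagents that add atoms: triisopropylsilyl trifluoromethanesulfonate, CC(C)[Si](C(C)C)(C(C)C)OS(=O)(=O)C(F)(F)F
Why: O-Silylation of the single free, unhindered phenol; the hindered non-nucleophilic base avoids the acyl transfer that imidazole or DMAP could cause with aryl acetates.

Step 4
Reactants: 5 2-methoxy-5-[(triisopropylsilyl)oxy]-1,3-phenylene diacetate
Product: 6 2-methoxy-5-[(triisopropylsilyl)oxy]benzene-1,3-diol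
Conditions: N2H4·H2O, THF/MeOH, 0 °C
Reagents that add atoms: none
Why: Hydrazinolysis of aryl acetates (acyl transfer to a neutral α-effect nucleophile) is fast at 0 °C and leaves the bulky aryl silyl ether alone; no phenoxide is formed, which limits air oxidation of the electron-rich diol.

Step 5
Reactants: 6 2-methoxy-5-[(triisopropylsilyl)oxy]benzene-1,3-diol
Product: 7 4-iodo-2-methoxy-5-[(triisopropylsilyl)oxy]benzene-1,3-diol
Conditions: NIS (1.0 equiv), CH2Cl2, −78 → −20 °C, dark
Reagents that add atoms: N-iodosuccinimide, O=C1CCC(=O)N1I
Why: Electrophilic aromatic iodination of a phloroglucinol-type ring; the two open positions of 6 are equivalent by symmetry, so mono-substitution can give only one constitution, and one equivalent of reagent at low temperature should stop at the mono-iodide.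

Step 6
Reactants: 7 4-iodo-2-methoxy-5-[(triisopropylsilyl)oxy]benzene-1,3-diol; 8 prenyl bromide (1-bromo-3-methylbut-2-ene)
Product: 9 2-iodo-6-methoxy-5-[(3-methylbut-2-en-1-yl)oxy]-3-[(triisopropylsilyl)oxy]phenol
Conditions: NaH (2.2 equiv), DMF, 0 °C; then 8 (1.0 equiv), −20 → 0 °C; AcOH quench
Reagents that add atoms: none
Why: Williamson O-alkylation (SN2) of the bis-phenoxide: the oxygen para to iodine is the more basic and the less hindered (neighbours OMe and H, against OMe and I for the other), so it should take the single equivalent of allylic bromide first, as dianions of dihydroxyarenes alkylate at the less acidic oxygen; C-alkylation is disfavoured in DMF and the only open ring carbon is flanked by the silyl ether.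

Step 7
Reactants: 10 vanillin (4-hydroxy-3-methoxybenzaldehyde)
Product: 11 3-methoxy-4-[(triisopropylsilyl)oxy]benzaldehyde
Conditions: TIPSCl, imidazole, DMF, rt
Reagents that add atoms: chlorotriisopropylsilane, CC(C)[Si](Cl)(C(C)C)C(C)C
Why: Imidazole-promoted O-silylation of a phenol; the bulky silyl ether is chosen to survive organolithium, amine and amide-base conditions and to leave with fluoride.

Step 8
Reactants: 11 3-methoxy-4-[(triisopropylsilyl)oxy]benzaldehyde
Product: 12 (4-ethynyl-2-methoxyphenoxy)triisopropylsilane
Conditions: Me3SiCHN2, n-BuLi, THF, −78 °C → rt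
Reagents that add atoms: (trimethylsilyl)diazomethane, C[Si](C)(C)C=[N+]=[N-]
Why: Colvin rearrangement: lithiated silyldiazomethane adds to the aldehyde, Peterson elimination gives a diazoalkene, loss of N2 gives an alkylidene carbene, and a 1,2-shift gives the terminal alkyne; no methoxide is present, so the para-formyl aryl silyl ether is not cleaved as it could be under carbonate/methanol homologation conditions.

Step 9
Reactants: 9 2-iodo-6-methoxy-5-[(3-methylbut-2-en-1-yl)oxy]-3-[(triisopropylsilyl)oxy]phenol; 12 (4-ethynyl-2-methoxyphenoxy)triisopropylsilane; 13 carbon monoxide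
Product: 16 8,3'-dimethoxy-7-[(3-methylbut-2-en-1-yl)oxy]-5,4'-bis[(triisopropylsilyl)oxy]flavone, via 2-hydroxyaryl ynone 14 (not isolated), via diethylamino enone 15 (not isolated)
Conditions: PdCl2(PPh3)2 (5 mol %), CO (5 bar), Et2NH, 80 °C
Reagents that add atoms: none
Why: PdCl2(PPh3)2 is reduced in situ to zerovalent palladium, which adds oxidatively to the C4a–I bond of 9; CO inserts to give an aroylpalladium iodide, the acetylide formed from 12 and Et2NH replaces iodide, and reductive elimination gives ynone 14 (C4a–C4 and C4–C3 formed). Et2NH then adds to the ynone to give β-amino enone 15, the C8a hydroxyl attacks C2 and the amine is expelled, closing ring C through O1–C2 by a 6-endo addition–elimination. The closest known reaction type is the palladium-catalysed carbonylative coupling of 2-iodophenols with terminal arylalkynes in a secondary amine, which gives flavones directly. Three selectivities are needed: CO insertion before alkynyl transfer (secured by CO pressure, the absence of copper and the electron-rich aryl group on palladium), 6-endo rather than 5-exo closure (secured by the enaminone pathway, in which C2 is the electrophilic carbon), and closure through O1 rather than O5 (secured by the silyl ether on O5). No stereocentre is formed. The prenyl ether should survive because ionisation of a trisubstituted allyl aryl ether by zerovalent palladium is far slower than oxidative addition to an aryl iodide, and the triisopropylsilyl ethers are inert to the amine at this temperature.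

Step 10
Reactants: 16 8,3'-dimethoxy-7-[(3-methylbut-2-en-1-yl)oxy]-5,4'-bis[(triisopropylsilyl)oxy]flavone
Product: 19 3-hydroxy-8,3'-dimethoxy-7-[(3-methylbut-2-en-1-yl)oxy]-5,4'-bis[(triisopropylsilyl)oxy]flavone, via 3-lithioflavone 17 (not isolated), via flavon-3-yl dimethyl boronate 18 (not isolated)
Conditions: LiN(i-Pr)2 (commercial solution), THF, −78 °C; B(OMe)3, −78 → 0 °C; AcOH, 30% H2O2, 0 °C → rt
Reagents that add atoms: hydrogen peroxide, OO
Why: Carbonyl-directed deprotonation of C3–H (vinylic, next to C4=O), borate capture and peroxide-induced 1,2-migration of C3 from boron to oxygen give the flavonol (metalation–borylation–oxidation of a flavone); acetic-acid-buffered hydrogen peroxide does not epoxidise the isolated trisubstituted alkene, and the amide base does not attack silyl or allyl ethers at −78 °C.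

Step 11
Reactants: 19 3-hydroxy-8,3'-dimethoxy-7-[(3-methylbut-2-en-1-yl)oxy]-5,4'-bis[(triisopropylsilyl)oxy]flavone
Product: 20 3,5-dihydroxy-2-(4-hydroxy-3-methoxyphenyl)-8-methoxy-7-[(3-methylbut-2-en-1-yl)oxy]-4H-chromen-4-one
Conditions: TBAF, AcOH, THF, 0 °C
Reagents that add atoms: none
Why: Fluoride cleavage of both aryl O–Si bonds; buffering with acetic acid keeps the liberated flavonol from base-promoted autoxidation, and since no acid, reductant or oxidant is involved the prenyl ether and the enol are untouched.

## Compound list

1 | 2-methoxyresorcinol (2-methoxybenzene-1,3-diol) | COc1c(O)cccc1O | starting material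
2 | 2-methoxy-1,3-phenylene diacetate | COc1c(OC(C)=O)cccc1OC(C)=O | intermediate
3 | 2-methoxy-5-(4,4,5,5-tetramethyl-1,3,2-dioxaborolan-2-yl)-1,3-phenylene diacetate | COc1c(OC(C)=O)cc(B2OC(C)(C)C(C)(C)O2)cc1OC(C)=O | intermediate
4 | 5-hydroxy-2-methoxy-1,3-phenylene diacetate | COc1c(OC(C)=O)cc(O)cc1OC(C)=O | intermediate
5 | 2-methoxy-5-[(triisopropylsilyl)oxy]-1,3-phenylene diacetate | COc1c(OC(C)=O)cc(O[Si](C(C)C)(C(C)C)C(C)C)cc1OC(C)=O | intermediate
6 | 2-methoxy-5-[(triisopropylsilyl)oxy]benzene-1,3-diol | COc1c(O)cc(O[Si](C(C)C)(C(C)C)C(C)C)cc1O | intermediate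
7 | 4-iodo-2-methoxy-5-[(triisopropylsilyl)oxy]benzene-1,3-diol | COc1c(O)cc(O[Si](C(C)C)(C(C)C)C(C)C)c(I)c1O | intermediate
8 | prenyl bromide (1-bromo-3-methylbut-2-ene) | CC(C)=CCBr | starting material
9 | 2-iodo-6-methoxy-5-[(3-methylbut-2-en-1-yl)oxy]-3-[(triisopropylsilyl)oxy]phenol | CC(C)[Si](C(C)C)(C(C)C)Oc1cc(OCC=C(C)C)c(OC)c(O)c1I | intermediate
10 | vanillin (4-hydroxy-3-methoxybenzaldehyde) | COc1cc(C=O)ccc1O | starting material
11 | 3-methoxy-4-[(triisopropylsilyl)oxy]benzaldehyde | COc1cc(C=O)ccc1O[Si](C(C)C)(C(C)C)C(C)C | intermediate
12 | (4-ethynyl-2-methoxyphenoxy)triisopropylsilane | C#Cc1ccc(O[Si](C(C)C)(C(C)C)C(C)C)c(OC)c1 | intermediate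
13 | carbon monoxide | [C-]#[O+] | starting material
14 | 1-{2-hydroxy-3-methoxy-4-[(3-methylbut-2-en-1-yl)oxy]-6-[(triisopropylsilyl)oxy]phenyl}-3-{3-methoxy-4-[(triisopropylsilyl)oxy]phenyl}prop-2-yn-1-one | COc1c(O)c(C(=O)C#Cc2ccc(O[Si](C(C)C)(C(C)C)C(C)C)c(OC)c2)c(O[Si](C(C)C)(C(C)C)C(C)C)cc1OCC=C(C)C | intermediate
15 | (E)-3-(diethylamino)-1-{2-hydroxy-3-methoxy-4-[(3-methylbut-2-en-1-yl)oxy]-6-[(triisopropylsilyl)oxy]phenyl}-3-{3-methoxy-4-[(triisopropylsilyl)oxy]phenyl}prop-2-en-1-one (drawn as the E isomer expected from amine addition; the geometry is lost on ring closure) | COc1c(O)c(C(=O)/C=C(\c2ccc(O[Si](C(C)C)(C(C)C)C(C)C)c(OC)c2)N(CC)CC)c(O[Si](C(C)C)(C(C)C)C(C)C)cc1OCC=C(C)C | intermediate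
16 | 8-methoxy-2-{3-methoxy-4-[(triisopropylsilyl)oxy]phenyl}-7-[(3-methylbut-2-en-1-yl)oxy]-5-[(triisopropylsilyl)oxy]-4H-chromen-4-one | CC(C)[Si](C(C)C)(C(C)C)Oc1ccc(-c2cc(=O)c3c(O[Si](C(C)C)(C(C)C)C(C)C)cc(OCC=C(C)C)c(OC)c3o2)cc1OC | intermediate
17 | 3-lithio derivative of 16 (lithium on C3) | CC(C)[Si](C(C)C)(C(C)C)Oc1ccc(-c2oc3c(OC)c(OCC=C(C)C)cc(O[Si](C(C)C)(C(C)C)C(C)C)c3c(=O)c2[Li])cc1OC | intermediate
18 | dimethyl {8-methoxy-2-{3-methoxy-4-[(triisopropylsilyl)oxy]phenyl}-7-[(3-methylbut-2-en-1-yl)oxy]-4-oxo-5-[(triisopropylsilyl)oxy]-4H-chromen-3-yl}boronate | CC(C)[Si](C(C)C)(C(C)C)Oc1ccc(-c2oc3c(OC)c(OCC=C(C)C)cc(O[Si](C(C)C)(C(C)C)C(C)C)c3c(=O)c2B(OC)OC)cc1OC | intermediate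
19 | 3-hydroxy-8-methoxy-2-{3-methoxy-4-[(triisopropylsilyl)oxy]phenyl}-7-[(3-methylbut-2-en-1-yl)oxy]-5-[(triisopropylsilyl)oxy]-4H-chromen-4-one | CC(C)[Si](C(C)C)(C(C)C)Oc1ccc(-c2oc3c(OC)c(OCC=C(C)C)cc(O[Si](C(C)C)(C(C)C)C(C)C)c3c(=O)c2O)cc1OC | intermediate
20 | 3,5-dihydroxy-2-(4-hydroxy-3-methoxyphenyl)-8-methoxy-7-[(3-methylbut-2-en-1-yl)oxy]-4H-chromen-4-one | COc1cc(-c2oc3c(OC)c(OCC=C(C)C)cc(O)c3c(=O)c2O)ccc1O | target

## Step count and least certain steps

Total step count: 11. Longest linear sequence: 9 steps (steps 1–6 and 9–11, from 1 to 20). The ring B branch (steps 7 and 8) has 2 steps.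

**Step 9 (key step).**
- **What may go wrong.** Zerovalent palladium may ionise the allylic C7–O bond and pass the prenyl group to the amine, so the ether is lost. The aroylpalladium intermediate may be captured by the amine, or coupling may occur without CO insertion and lead to a benzofuran. Oxidative addition may be slow, because the iodide is electron-rich and flanked by two oxygen substituents.
- **Fallback.** This sets out from 9 and 12, makes C4a–C4 by acylation of an aryllithium and takes C4 from a preformed acyl carbon. 12 would be deprotonated (n-BuLi, THF, −78 °C) and trapped with N-methoxy-N-methylcarbamoyl chloride to give N-methoxy-3-{3-methoxy-4-[(triisopropylsilyl)oxy]phenyl}-N-methylprop-2-ynamide F1. 9 would be treated with n-BuLi (2.1 equiv, THF, −78 °C; phenoxide formation, then iodine–lithium exchange) and acylated by F1. The temperature is held at −78 °C so that the bulky silyl group does not migrate from oxygen to carbon. Work-up should give ynone 14, where the detour rejoins the route. Diethylamine (EtOH, rt to 50 °C) then closes 14 to 16 through 15, as in the second half of step 9.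

**Step 6.**
- **What may go wrong.** Alkylation at the wrong oxygen or at both, because the two phenoxides differ by only about one pKa unit and by the size of one ortho neighbour.
- **Fallback.** This sets out from 7 and lets the ring closure tell the two hydroxyls apart. 7 would go without alkylation into the carbonylative coupling with 12 and 13 under the conditions of step 9. Only the hydroxyl ortho to the new ketone can cyclise, so this should give 7-hydroxy-8,3'-dimethoxy-5,4'-bis[(triisopropylsilyl)oxy]flavone F2. Its single free phenol would then be alkylated with 8 (K2CO3, acetone, rt) to give 16, where the route is rejoined with the step count unchanged.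

**Step 10.**
- **What may go wrong.** The C3-metalated pyranone may fragment by β-elimination of the ring oxygen (reverting to the ynone phenoxide). Metalation may be incomplete, or the boronate may be protonated off before oxidation.
- **Fallback.** This sets out from 7 and brings in the 3-oxygen by epoxidation of C2=C3 before any isolated alkene is present. 7 would be carried to the 7-hydroxyflavone F2 as in the detour for step 6. Acetylation (Ac2O, pyridine) gives 7-acetoxy-8,3'-dimethoxy-5,4'-bis[(triisopropylsilyl)oxy]flavone F3. Dimethyldioxirane (acetone, 0 °C → rt) epoxidises C2=C3, and the epoxide should open, with a trace of TsOH if needed, to 7-acetoxy-3-hydroxy-8,3'-dimethoxy-5,4'-bis[(triisopropylsilyl)oxy]flavone F4. Hydrazinolysis (N2H4·H2O, THF, 0 °C) gives 3,7-dihydroxy-8,3'-dimethoxy-5,4'-bis[(triisopropylsilyl)oxy]flavone F5. One equivalent each of K2CO3 and 8 in acetone should alkylate the far more acidic 7-hydroxyl and leave the chelated 3-hydroxyl, giving 19, where the route is rejoined.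

**Step 5.**
- **What may go wrong.** Twofold iodination or oxidative degradation of the very electron-rich diol.
- **Fallback.** This sets out from 5 and iodinates before the phenols are freed. NIS with catalytic CF3CO2H in MeCN should give 4-iodo-2-methoxy-5-[(triisopropylsilyl)oxy]-1,3-phenylene diacetate F6. The two open positions are still equivalent, and the less activated ring makes a second iodination slower. Hydrazinolysis as in step 4 then gives 7, where the route is rejoined.

## Further compounds

F1 | step 9 | N-methoxy-3-{3-methoxy-4-[(triisopropylsilyl)oxy]phenyl}-N-methylprop-2-ynamide | CON(C)C(=O)C#Cc1ccc(O[Si](C(C)C)(C(C)C)C(C)C)c(OC)c1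
F2 | step 6 | 7-hydroxy-8,3'-dimethoxy-5,4'-bis[(triisopropylsilyl)oxy]flavone | CC(C)[Si](C(C)C)(C(C)C)Oc1ccc(-c2cc(=O)c3c(O[Si](C(C)C)(C(C)C)C(C)C)cc(O)c(OC)c3o2)cc1OC
F3 | step 10 | 7-acetoxy-8,3'-dimethoxy-5,4'-bis[(triisopropylsilyl)oxy]flavone | CC(C)[Si](C(C)C)(C(C)C)Oc1ccc(-c2cc(=O)c3c(O[Si](C(C)C)(C(C)C)C(C)C)cc(OC(C)=O)c(OC)c3o2)cc1OC
F4 | step 10 | 7-acetoxy-3-hydroxy-8,3'-dimethoxy-5,4'-bis[(triisopropylsilyl)oxy]flavone | CC(C)[Si](C(C)C)(C(C)C)Oc1ccc(-c2oc3c(OC)c(OC(C)=O)cc(O[Si](C(C)C)(C(C)C)C(C)C)c3c(=O)c2O)cc1OC
F5 | step 10 | 3,7-dihydroxy-8,3'-dimethoxy-5,4'-bis[(triisopropylsilyl)oxy]flavone | CC(C)[Si](C(C)C)(C(C)C)Oc1ccc(-c2oc3c(OC)c(O)cc(O[Si](C(C)C)(C(C)C)C(C)C)c3c(=O)c2O)cc1OC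
F6 | step 5 | 4-iodo-2-methoxy-5-[(triisopropylsilyl)oxy]-1,3-phenylene diacetate | COc1c(OC(C)=O)cc(O[Si](C(C)C)(C(C)C)C(C)C)c(I)c1OC(C)=O
A1 | alternative 1 | 4-(benzyloxy)-2-(tert-butyldimethylsilyloxy)furan | CC(C)(C)[Si](C)(C)Oc1cc(OCc2ccccc2)co1
A2 | alternative 1 | methyl 3-bromopropiolate | COC(=O)C#CBr
A3 | alternative 1 | methyl 4-(benzyloxy)-2-bromo-6-(tert-butyldimethylsilyloxy)-3-hydroxybenzoate | COC(=O)c1c(Br)c(O)c(OCc2ccccc2)cc1O[Si](C)(C)C(C)(C)C
A4 | alternative 2 | 6-methoxy-3-(methoxymethoxy)-5-(prenyloxy)-2-{2-[2-(trimethylsilyl)ethoxy]-2-(triphenylphosphoranylidene)acetyl}phenyl 3-methoxy-4-(methoxymethoxy)benzoate | COc1cc(C(=O)Oc2c(OC)c(OCC=C(C)C)cc(OCOC)c2C(=O)C(OCC[Si](C)(C)C)=P(c3ccccc3)(c3ccccc3)c3ccccc3)ccc1OCOC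
A5 | alternative 2 | 5,4'-bis(methoxymethoxy)-8,3'-dimethoxy-7-(prenyloxy)-3-[2-(trimethylsilyl)ethoxy]flavone | COCOc1ccc(-c2oc3c(OC)c(OCC=C(C)C)cc(OCOC)c3c(=O)c2OCC[Si](C)(C)C)cc1OC
A6 | alternative 3 | (E)-2-(benzyloxy)-3-[3,5-bis(benzyloxy)-2-methoxyphenoxy]-3-[4-(benzyloxy)-3-methoxyphenyl]acrylic acid | OC(=O)/C(OCc1ccccc1)=C(\Oc1cc(OCc2ccccc2)cc(OCc2ccccc2)c1OC)c1ccc(OCc2ccccc2)c(OC)c1
A7 | alternative 3 | 3,5,7,4'-tetrakis(benzyloxy)-8,3'-dimethoxyflavone | COc1cc(-c2oc3c(OC)c(OCc4ccccc4)cc(OCc4ccccc4)c3c(=O)c2OCc2ccccc2)ccc1OCc1ccccc1
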